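4.3 percentage points is where I start: the red run gained that much less target in its last 10.0 h than in its first 10.0 h.

| flask | starting material | free enzyme | temperature | remark | time |
|---|---|---|---|---|---|
| blue | 0.020 M | 1.2 µM | 0 °C | run made earlier |  |
| red | 0.020 M | 1.8 µM | 15 °C | run made earlier |  |
| ochre | 0.030 M | 2.4 µM | 0 °C | run made earlier |  |
| north-east | 0.020 M | 2.4 µM | 5 °C |  | 3.0 d |
| south-west | 0.020 M | 2.4 µM |  | at 25 °C until 15 h, from then on at 5 °C | 3.0 d |
| east | 0.020 M | 2.4 µM | 25 °C |  | 3.0 d |

| run | time / h | target / % |
|---|---|---|
| blue | 3.00 | 2.4 |
| blue | 6.00 | 3.4 |
| blue | 12.0 | 6.6 |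
| blue | 25.0 | 13.5 |
| blue | 40.0 | 21.7 |
| red | 5.00 | 13.3 |
| red | 10.0 | 25.8 |
| red | 15.0 | 38.0 |
| red | 20.0 | 49.5 |
| red | 25.0 | 59.5 |
| ochre | 3.00 | 2.4 |
| ochre | 6.00 | 3.0 |
| ochre | 12.0 | 7.5 |
| ochre | 25.0 | 15.3 |
| ochre | 40.0 | 24.4 |

(standard deviation of a reading: 0.5 percentage points)

- the flask with the highest amount of target, in percent of the starting material charged ("all alike" if they lie within 1.5 percentage points) (north-east / south-west / east / all alike)
- final target, as a percentage of the starting material charged, in north-east
- final target, as a percentage of the starting material charged, in south-west
- final target, as a percentage of the starting material charged, in east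

- what may be going on: free enzyme -> unfolded enzyme; starting material + free enzyme -> target + free enzyme; target + free enzyme <-> isomer of the product + free enzyme

**What does that gap measure?** Red made 0.0258 h⁻¹ of its charge early and 0.0215 h⁻¹ late, while the target on hand rose by 36 points. If the whole fall is target turning into its isomer, a loss that grows with the target present, the loss constant is 0.0120 h⁻¹.

**Couldn't thinning starting material explain it?** It may explain part of it. Ochre made less target per enzyme than blue from a richer charge, but that compares charges of 0.020 M and 0.030 M, and red's late stretch lies below both. So I can exclude neither thinning nor dying enzyme, either of which would make my loss constant read too high, and the gap itself carries a scatter of 0.87 points.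

**What do you carry to the new flasks?** Target's half-life, the time in which the target on hand halves once nothing makes it. I scale the loss with enzyme, and assume it warms like the making, which rose 3.17 times per enzyme from blue to red. That gives 20.1 h at the temperature of east and 93.5 h at that of north-east.

**And how long does making last?** At the scaled early rate, the charge lasts 13.5 h in east and 62.7 h in north-east.

**So east?** East then stands 2.91 half-lives with nothing being made, and I reckon 10.6 %. South-west pays at the warm rate until 15 h, then at the cold one, giving 49.7 %. North-east has a half-life longer than its time, giving 74.7 %, the best of the flasks.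

The forecast also names north-east, but with 88 %, 70 % and 63 % for north-east, south-west and east, and its east stands well above mine. Its grounds for the warm flask: “Unfolding should be steeply temperature dependent”.

The flasks give 76.0 % in north-east, 66.0 % in south-west and 29.0 % in east, so the highest is north-east.

    free enzyme → unfolded enzyme (k = 0.00110 h⁻¹, Ea = 236 kJ mol⁻¹)
    starting material + free enzyme → target + free enzyme, rate k2*[starting material]*[free enzyme]/(1 + ([starting material]/Km2) + ([starting material]/Ksi2)^2) (49.0 mM, 14.0 mM, k = 1.00 × 10⁵ L mol⁻¹ h⁻¹, Ea = 50.0 kJ mol⁻¹)
    target + free enzyme ⇌ isomer of the product + free enzyme, rate k3*[free enzyme]*[target] forward; the back reaction follows from the equilibrium constant (K = 20.0, k = 8900 L mol⁻¹ h⁻¹, Ea = 51.0 kJ mol⁻¹, ΔH = 18.0 kJ mol⁻¹)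
    (constants at 25 °C)

In east, target was made 7.08 times faster than it was used up at 0.290 d; by 1.50 d starting material stood at 0.0874 %, while the step to the isomer went on and took target from 56.6 % to 29.0 % at 3.00 d. The half-life of that step in east is 1.39 d, longer than my 20.1 h, and target falls towards an equilibrium share of 4.76 %. Applied to the excess over that share, this half-life gives 13.7 % for the same flask left until 5.0 d, which holds 14.0 % target.

(The numbers in the tables were computed from invented constants; the scatter is artificial.)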